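**Retrosynthetic overview**
1. Amaurone A 29 ⇐ Stille coupling (C–C bond between the two inner diene units) of ring (E)-vinyl iodide 18 with pyrone dienylstannane 28; 28 comes from ethylpyrone 23 by vinylogous aldol/dehydration.
2. 18 ⇐ propynyl triol acetate 16 ⇐ bicyclic endoperoxide 13 by syn-dihydroxylation, acetylation and O–O reduction; all four C–O stereocentres are set on the peroxide bicycle.
3. 13 ⇐ [4+2] cycloaddition of singlet oxygen to the cis-5,6-disubstituted cyclohexa-1,3-diene 12 (key ring-forming cycloaddition).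
4. 12 ⇐ cyclohex-3-enone 10 (enol triflate, methylation) ⇐ RCM of dienone 9 ⇐ Eschenmoser–Claisen [3,3] rearrangement of (2R,3E)-hept-3-en-5-yn-2-ol 4 (sets the two carbon stereocentres) ⇐ (R)-but-3-yn-2-ol 1.
5. Ring order: carbocycle (RCM), then 2,3-dioxabicyclo[2.2.2]octene (¹O₂), reopened to the cyclohexane; the pyranone is made separately by triketide lactonisation.

Assumption: 1-bromoprop-1-yne 2, amide acetal 5 and stannyl alcohol 24 are taken as catalogue items; ring atoms are called C1–C6 in target-SMILES order (C1 side-chain carbon, C2 CHMe, C3 C(Me)OH, C4 CHOAc, C5 C(Me)OH, C6 CHOH).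

**Route**

Step 1
Reactants: 1 (R)-but-3-yn-2-ol; 2 1-bromoprop-1-yne
Product: 3 (R)-hepta-3,5-diyn-2-ol
Conditions: CuCl (5 mol%), NH2OH·HCl, 30% aq. n-BuNH2, 0 °C to rt
Reagents that add atoms: none
Why: Cadiot–Chodkiewicz Cu(I) coupling of a terminal alkyne with a 1-bromoalkyne gives the unsymmetrical diyne and leaves the bought carbinol stereocentre untouched.

Step 2
Reactants: 3 (R)-hepta-3,5-diyn-2-ol
Product: 4 (2R,3E)-hept-3-en-5-yn-2-ol
Conditions: Red-Al, THF, 0 °C to rt; aq. Rochelle salt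
Reagents that add atoms: none
Why: Alkoxide-directed trans-hydroalumination reduces only the propargylic triple bond, and protonolysis gives the (E)-allylic alcohol with the distal alkyne and the stereocentre intact.

Step 3
Reactants: 4 (2R,3E)-hept-3-en-5-yn-2-ol; 5 1,1-dimethoxy-N,N-dimethylpropan-1-amine
Product: 7 (2S,3S,4E)-N,N,2-trimethyl-3-(prop-1-yn-1-yl)hex-4-enamide, via ketene N,O-acetal 6 (not isolated)
Conditions: xylenes, 140 °C, MeOH distilled off
Reagents that add atoms: none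
Why: Eschenmoser–Claisen [3,3]-sigmatropic rearrangement through a chair with the carbinol methyl equatorial and the (Z)-ketene N,O-acetal transfers the C–O chirality of 4 to the new C–C bond, setting ring C1 and C2 anti (cis in the later ring) with the new alkene E; the minor syn isomer (expected about 1 part in 8–10) is removed by chromatography.

Step 4
Reactants: 7 (2S,3S,4E)-N,N,2-trimethyl-3-(prop-1-yn-1-yl)hex-4-enamide; 8 (2-methylprop-2-en-1-yl)magnesium chloride
Product: 9 (5S,6S,7E)-2,5-dimethyl-6-(prop-1-yn-1-yl)nona-1,7-dien-4-one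
Conditions: THF, −78 to −40 °C; AcOH quench at −78 °C, pH 7 buffer
Reagents that add atoms: none
Why: Acyl substitution of the tertiary amide by the allylic Grignard stops at the magnesium hemiaminal until the cold acidic quench, which gives the β,γ-unsaturated ketone without over-addition, conjugation or α-epimerisation.

Step 5
Reactants: 9 (5S,6S,7E)-2,5-dimethyl-6-(prop-1-yn-1-yl)nona-1,7-dien-4-one
Product: 10 (5S,6S)-3,6-dimethyl-5-(prop-1-yn-1-yl)cyclohex-3-en-1-one
Conditions: Grubbs II (5 mol%), 1,4-benzoquinone (10 mol%), CH2Cl2 (5 mM), 40 °C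
Reagents that add atoms: none
Why: Ring-closing metathesis initiates at the propenyl group and closes onto the methallyl alkene to the six-membered trisubstituted cyclohexenone with loss of propene, the methyl-capped alkyne being a poor partner and benzoquinone suppressing alkene migration.

Step 6
Reactants: 10 (5S,6S)-3,6-dimethyl-5-(prop-1-yn-1-yl)cyclohex-3-en-1-one
Product: 11 (5S,6S)-3,6-dimethyl-5-(prop-1-yn-1-yl)cyclohexa-1,3-dien-1-yl trifluoromethanesulfonate
Conditions: KHMDS (1.05 equiv), THF, −78 °C; PhNTf2, −78 to 0 °C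
Reagents that add atoms: N-phenylbis(trifluoromethanesulfonimide), O=S(=O)(N(c1ccccc1)S(=O)(=O)C(F)(F)F)C(F)(F)F
Why: Deprotonation at the doubly activated CH2 (α to C=O and allylic) gives the linear dienolate, whose O-triflation gives the 1,3-dienyl triflate without touching either stereocentre.

Step 7
Reactants: 11 (5S,6S)-3,6-dimethyl-5-(prop-1-yn-1-yl)cyclohexa-1,3-dien-1-yl trifluoromethanesulfonate
Product: 12 (5S,6S)-1,3,6-trimethyl-5-(prop-1-yn-1-yl)cyclohexa-1,3-diene
Conditions: MeZnCl, Pd(PPh3)4 (5 mol%), THF, rt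
Reagents that add atoms: methylzinc chloride, C[Zn]Cl
Why: Negishi cross-coupling of the alkenyl triflate installs the C3 methyl with the diene position fixed by the triflate, and the air-sensitive diene is used directly.

Step 8
Reactants: 12 (5S,6S)-1,3,6-trimethyl-5-(prop-1-yn-1-yl)cyclohexa-1,3-diene
Product: 13 (1R,4S,7S,8S)-1,5,7-trimethyl-8-(prop-1-yn-1-yl)-2,3-dioxabicyclo[2.2.2]oct-5-ene (peroxide bridge anti to the 7-methyl and 8-propynyl groups)
Conditions: O2, TPP (0.5 mol%), white LEDs, CH2Cl2, −30 °C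
Reagents that add atoms: dioxygen, O=O
Why: Suprafacial [4+2] cycloaddition of singlet oxygen to the cyclohexadiene occurs on the face opposite the two cis substituents, setting the C3–O and C6–O stereocentres cis to each other and trans to C1/C2.

Step 9
Reactants: 13 (1R,4S,7S,8S)-1,5,7-trimethyl-8-(prop-1-yn-1-yl)-2,3-dioxabicyclo[2.2.2]oct-5-ene
Product: 14 (1R,4S,5R,6S,7S,8S)-1,5,7-trimethyl-8-(prop-1-yn-1-yl)-2,3-dioxabicyclo[2.2.2]octane-5,6-diol (both OH on the peroxide side)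
Conditions: OsO4 (5 mol%), NMO, acetone/H2O 4:1, rt
Reagents that add atoms: osmium tetroxide, O=[Os](=O)(=O)=O; N-methylmorpholine N-oxide, C[N+]1([O-])CCOCC1; water, O
Why: Upjohn syn-dihydroxylation of the bridging alkene should take place from the peroxide side because the other face is covered by the methyl and propynyl groups that both point at the π-bond, setting C4 and C5 with all four oxygens cis.

Step 10
Reactants: 14 (1R,4S,5R,6S,7S,8S)-1,5,7-trimethyl-8-(prop-1-yn-1-yl)-2,3-dioxabicyclo[2.2.2]octane-5,6-diol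
Product: 15 (1R,4S,5R,6S,7S,8S)-5-hydroxy-1,5,7-trimethyl-8-(prop-1-yn-1-yl)-2,3-dioxabicyclo[2.2.2]octan-6-yl acetate (numbered as 14)
Conditions: Ac2O, pyridine, DMAP (5 mol%), CH2Cl2, 0 °C
Reagents that add atoms: acetic anhydride, CC(=O)OC(C)=O
Why: Acylation takes the only secondary hydroxyl (C4) while the tertiary one is inert and the other two oxygens are still masked in the peroxide, and the cold weakly basic medium avoids Kornblum–DeLaMare opening.

Step 11
Reactants: 15 (1R,4S,5R,6S,7S,8S)-5-hydroxy-1,5,7-trimethyl-8-(prop-1-yn-1-yl)-2,3-dioxabicyclo[2.2.2]octan-6-yl acetate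
Product: 16 (1R,2S,3S,4S,5S,6R)-2,3,6-trihydroxy-2,5,6-trimethyl-4-(prop-1-yn-1-yl)cyclohexyl acetate
Conditions: Zn dust, AcOH, CH2Cl2, rt
Reagents that add atoms: none
Why: Reductive cleavage of the O–O bond leaves both C–O bonds in place, releasing the cis C3/C6 hydroxyls with retention while acetate and alkyne survive.

Step 12
Reactants: 16 (1R,2S,3S,4S,5S,6R)-2,3,6-trihydroxy-2,5,6-trimethyl-4-(prop-1-yn-1-yl)cyclohexyl acetate
Product: 18 (1R,2S,3S,4S,5S,6R)-2,3,6-trihydroxy-4-[(1E)-2-iodoprop-1-en-1-yl]-2,5,6-trimethylcyclohexyl acetate, via vinylstannane 17 (not isolated)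
Conditions: Bu3SnH, PdCl2(PPh3)2 (5 mol%), THF, 0 °C to rt; then I2, CH2Cl2, 0 °C
Reagents that add atoms: iodine, II; tributyltin hydride, CCCC[SnH](CCCC)CCCC (its tin stays only in 17)
Why: Pd-catalysed syn-hydrostannation puts tin on the methyl-bearing alkyne carbon, away from the branched ring carbon, and iododestannylation with retention gives the (E)-iodide.

Step 13
Reactants: 19 methyl 2-methyl-3-oxopentanoate; 20 N-methoxy-N-methylpropanamide
Product: 22 6-ethyl-4-hydroxy-3,5-dimethyl-2H-pyran-2-one, via triketo ester 21 (not isolated)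
Conditions: LDA (2.2 equiv), THF, −78 to 0 °C; 20, −78 °C to rt; aq. HCl; crude, DBU, PhMe, 110 °C
Reagents that add atoms: none
Why: γ-Acylation of the β-keto ester dianion by the Weinreb amide gives the 3,5-dioxo ester, which lactonises through its enol under DBU to the 4-hydroxy-2-pyranone.

Step 14
Reactants: 22 6-ethyl-4-hydroxy-3,5-dimethyl-2H-pyran-2-one
Product: 23 6-ethyl-2-methoxy-3,5-dimethyl-4H-pyran-4-one
Conditions: MeOTf, CH2Cl2, rt; aq. NaHCO3
Reagents that add atoms: methyl trifluoromethanesulfonate, COS(=O)(=O)C(F)(F)F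
Why: A hard methylating agent alkylates the lactone carbonyl oxygen of the neutral hydroxypyranone, and loss of the OH proton gives the 2-methoxy-4-pyranone rather than the 4-methoxy-2-pyranone.

Step 15
Reactants: 24 (2E)-3-(tributylstannyl)prop-2-en-1-ol
Product: 25 (2E)-3-(tributylstannyl)prop-2-enal
Conditions: MnO2, CH2Cl2, rt
Reagents that add atoms: none
Why: Mild allylic oxidation gives the enal without touching the vinylstannane or its geometry.

Step 16
Reactants: 23 6-ethyl-2-methoxy-3,5-dimethyl-4H-pyran-4-one; 25 (2E)-3-(tributylstannyl)prop-2-enal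
Product: 26 6-[(4E)-3-hydroxy-5-(tributylstannyl)pent-4-en-2-yl]-2-methoxy-3,5-dimethyl-4H-pyran-4-one (diastereomer mixture)
Conditions: LiHMDS, THF, −78 °C; then 25; aq. NH4Cl
Reagents that add atoms: none
Why: The vinylogous lithium enolate formed at the 6-ethyl CH2 adds 1,2 to the enal (vinylogous aldol); both new stereocentres are removed in the next step.

Step 17
Reactants: 26 6-[(4E)-3-hydroxy-5-(tributylstannyl)pent-4-en-2-yl]-2-methoxy-3,5-dimethyl-4H-pyran-4-one
Product: 28 2-methoxy-3,5-dimethyl-6-[(2E,4E)-5-(tributylstannyl)penta-2,4-dien-2-yl]-4H-pyran-4-one, via allylic mesylate 27 (not isolated)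
Conditions: MsCl, Et3N, CH2Cl2, 0 °C; then DBU, rt
Reagents that add atoms: none
Why: Mesylation followed by E1cB elimination through the vinylogous pyranone anion gives the conjugated (E)-trisubstituted alkene.

Step 18
Reactants: 18 (1R,2S,3S,4S,5S,6R)-2,3,6-trihydroxy-4-[(1E)-2-iodoprop-1-en-1-yl]-2,5,6-trimethylcyclohexyl acetate; 28 2-methoxy-3,5-dimethyl-6-[(2E,4E)-5-(tributylstannyl)penta-2,4-dien-2-yl]-4H-pyran-4-one
Product: 29 Amaurone A, (1R,2S,3S,4R,5S,6R)-2,3,6-trihydroxy-4-[(1E,3E,5E)-6-(6-methoxy-3,5-dimethyl-4-oxo-4H-pyran-2-yl)-2-methylhepta-1,3,5-trien-1-yl]-2,5,6-trimethylcyclohexyl acetate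
Conditions: Pd2(dba)3 (5 mol%), AsPh3 (20 mol%), DMF, rt, dark
Reagents that add atoms: none
Why: Stille coupling joins the two sp2 carbons with retention of both alkene geometries under neutral conditions that tolerate the free hydroxyls, the acetate and the pyranone, giving the all-E triene.

**Compound list**
1 | (R)-but-3-yn-2-ol | C[C@@H](O)C#C | starting material
2 | 1-bromoprop-1-yne | CC#CBr | starting material
3 | (R)-hepta-3,5-diyn-2-ol | C[C@@H](O)C#CC#CC | intermediate
4 | (2R,3E)-hept-3-en-5-yn-2-ol | C[C@@H](O)/C=C/C#CC | intermediate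
5 | 1,1-dimethoxy-N,N-dimethylpropan-1-amine | CCC(OC)(OC)N(C)C | starting material
6 | (1Z)-1-{[(2R,3E)-hept-3-en-5-yn-2-yl]oxy}-N,N-dimethylprop-1-en-1-amine | C/C=C(\O[C@H](C)/C=C/C#CC)N(C)C | intermediate (not isolated)
7 | (2S,3S,4E)-N,N,2-trimethyl-3-(prop-1-yn-1-yl)hex-4-enamide | CN(C)C(=O)[C@@H](C)[C@@H](C#CC)/C=C/C | intermediate
8 | (2-methylprop-2-en-1-yl)magnesium chloride | CC(=C)C[Mg]Cl | starting material
9 | (5S,6S,7E)-2,5-dimethyl-6-(prop-1-yn-1-yl)nona-1,7-dien-4-one | CC(=C)CC(=O)[C@@H](C)[C@@H](C#CC)/C=C/C | intermediate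
10 | (5S,6S)-3,6-dimethyl-5-(prop-1-yn-1-yl)cyclohex-3-en-1-one | O=C1CC(C)=C[C@H](C#CC)[C@@H]1C | intermediate
11 | (5S,6S)-3,6-dimethyl-5-(prop-1-yn-1-yl)cyclohexa-1,3-dien-1-yl trifluoromethanesulfonate | O=S(=O)(OC1=CC(C)=C[C@H](C#CC)[C@@H]1C)C(F)(F)F | intermediate
12 | (5S,6S)-1,3,6-trimethyl-5-(prop-1-yn-1-yl)cyclohexa-1,3-diene | CC1=CC(C)=C[C@H](C#CC)[C@@H]1C | intermediate
13 | (1R,4S,7S,8S)-1,5,7-trimethyl-8-(prop-1-yn-1-yl)-2,3-dioxabicyclo[2.2.2]oct-5-ene | CC#C[C@@H]2[C@H](C)[C@@](C)(O3)C=C(C)[C@H]2O3 | intermediate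
14 | (1R,4S,5R,6S,7S,8S)-1,5,7-trimethyl-8-(prop-1-yn-1-yl)-2,3-dioxabicyclo[2.2.2]octane-5,6-diol | CC#C[C@@H]2[C@H](C)[C@@](C)(O3)[C@@H](O)[C@@](C)(O)[C@H]2O3 | intermediate
15 | (1R,4S,5R,6S,7S,8S)-5-hydroxy-1,5,7-trimethyl-8-(prop-1-yn-1-yl)-2,3-dioxabicyclo[2.2.2]octan-6-yl acetate (numbered as 14) | CC#C[C@@H]2[C@H](C)[C@@](C)(O3)[C@@H](OC(C)=O)[C@@](C)(O)[C@H]2O3 | intermediate
16 | (1R,2S,3S,4S,5S,6R)-2,3,6-trihydroxy-2,5,6-trimethyl-4-(prop-1-yn-1-yl)cyclohexyl acetate | CC#C[C@@H]1[C@H](C)[C@@](C)(O)[C@@H](OC(C)=O)[C@@](C)(O)[C@H]1O | intermediate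
17 | (1R,2S,3S,4S,5S,6R)-2,3,6-trihydroxy-2,5,6-trimethyl-4-[(1E)-2-(tributylstannyl)prop-1-en-1-yl]cyclohexyl acetate | CCCC[Sn](CCCC)(CCCC)/C(C)=C/[C@@H]1[C@H](C)[C@@](C)(O)[C@@H](OC(C)=O)[C@@](C)(O)[C@H]1O | intermediate (not isolated)
18 | (1R,2S,3S,4S,5S,6R)-2,3,6-trihydroxy-4-[(1E)-2-iodoprop-1-en-1-yl]-2,5,6-trimethylcyclohexyl acetate | I/C(C)=C/[C@@H]1[C@H](C)[C@@](C)(O)[C@@H](OC(C)=O)[C@@](C)(O)[C@H]1O | intermediate
19 | methyl 2-methyl-3-oxopentanoate | CCC(=O)C(C)C(=O)OC | starting material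
20 | N-methoxy-N-methylpropanamide | CCC(=O)N(C)OC | starting material
21 | methyl 2,4-dimethyl-3,5-dioxoheptanoate | CCC(=O)C(C)C(=O)C(C)C(=O)OC | intermediate (not isolated)
22 | 6-ethyl-4-hydroxy-3,5-dimethyl-2H-pyran-2-one | CCc1oc(=O)c(C)c(O)c1C | intermediate
23 | 6-ethyl-2-methoxy-3,5-dimethyl-4H-pyran-4-one | CCc1oc(OC)c(C)c(=O)c1C | intermediate
24 | (2E)-3-(tributylstannyl)prop-2-en-1-ol | CCCC[Sn](CCCC)(CCCC)/C=C/CO | starting material
25 | (2E)-3-(tributylstannyl)prop-2-enal | CCCC[Sn](CCCC)(CCCC)/C=C/C=O | intermediate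
26 | 6-[(4E)-3-hydroxy-5-(tributylstannyl)pent-4-en-2-yl]-2-methoxy-3,5-dimethyl-4H-pyran-4-one (diastereomer mixture) | COc1oc(C(C)C(O)/C=C/[Sn](CCCC)(CCCC)CCCC)c(C)c(=O)c1C | intermediate
27 | (4E)-2-(6-methoxy-3,5-dimethyl-4-oxo-4H-pyran-2-yl)-5-(tributylstannyl)pent-4-en-3-yl methanesulfonate | COc1oc(C(C)C(OS(C)(=O)=O)/C=C/[Sn](CCCC)(CCCC)CCCC)c(C)c(=O)c1C | intermediate (not isolated)
28 | 2-methoxy-3,5-dimethyl-6-[(2E,4E)-5-(tributylstannyl)penta-2,4-dien-2-yl]-4H-pyran-4-one | COc1oc(/C(C)=C/C=C/[Sn](CCCC)(CCCC)CCCC)c(C)c(=O)c1C | intermediate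
29 | Amaurone A, (1R,2S,3S,4R,5S,6R)-2,3,6-trihydroxy-4-[(1E,3E,5E)-6-(6-methoxy-3,5-dimethyl-4-oxo-4H-pyran-2-yl)-2-methylhepta-1,3,5-trien-1-yl]-2,5,6-trimethylcyclohexyl acetate | COc1oc(/C(C)=C/C=C/C(C)=C/[C@@H]2[C@H](C)[C@@](C)(O)[C@@H](OC(C)=O)[C@@](C)(O)[C@H]2O)c(C)c(=O)c1C | target

**Count and risks**

Total step count: 18. Longest linear sequence: 13 (steps 1–12, then 18); the pyranone branch is steps 13–17.

The three steps most likely to fail:

Step 4 (allylic Grignard on a dimethylamide: over-addition or drift of the β,γ-enone into conjugation). The fallback sets out from 4 and comes back at 9. Alcohol 4 is acylated with propanoic anhydride (Et3N, DMAP) to (2R,3E)-hept-3-en-5-yn-2-yl propanoate F1. Ireland–Claisen rearrangement (LDA, THF, −78 °C; TMSCl; warm to rt; aq. HCl) through the same chair gives (2S,3S,4E)-2-methyl-3-(prop-1-yn-1-yl)hex-4-enoic acid F2, usually with better anti selectivity than the amide-acetal variant. CDI and MeNHOMe·HCl turn it into (2S,3S,4E)-N-methoxy-N,2-dimethyl-3-(prop-1-yn-1-yl)hex-4-enamide F3, whose chelated adduct with 8 releases 9 only on quench.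

Step 9 (face of osmylation on the peroxide bicycle; unsubstituted analogues are attacked anti to the O–O bridge). The fallback sets out from 13 and comes back at 16. Thiourea in MeOH reduces 13 to (1R,4S,5S,6S)-1,3,6-trimethyl-5-(prop-1-yn-1-yl)cyclohex-2-ene-1,4-diol F4. TESCl/imidazole silylates only the secondary allylic hydroxyl to give the 4-O-triethylsilyl ether F5. Hydrogen-bond-directed dihydroxylation (OsO4·TMEDA, CH2Cl2, −78 °C), guided by the free tertiary allylic OH, delivers both new hydroxyls syn to it in the silyl-protected tetraol F6. Ac2O/DMAP acetylates the one free secondary OH to the silyl-protected acetate F7, and HF·pyridine removes the silyl group to reach 16.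

Step 12 (regiochemistry of hydrostannation on an internal alkyne next to three free hydroxyls). The fallback sets out from 16 and comes back at 18. Pt-catalysed syn-hydrosilylation (Et3SiH, Karstedt catalyst/P(t-Bu)3, THF, 50 °C) places silicon on the methyl-bearing carbon to give (1R,2S,3S,4S,5S,6R)-2,3,6-trihydroxy-2,5,6-trimethyl-4-[(1E)-2-(triethylsilyl)prop-1-en-1-yl]cyclohexyl acetate F8. Iododesilylation with NIS in HFIP at 0 °C gives 18 with retention.

**Further compounds**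
F1 | step 4 | (2R,3E)-hept-3-en-5-yn-2-yl propanoate | CCC(=O)O[C@H](C)/C=C/C#CC
F2 | step 4 | (2S,3S,4E)-2-methyl-3-(prop-1-yn-1-yl)hex-4-enoic acid | OC(=O)[C@@H](C)[C@@H](C#CC)/C=C/C
F3 | step 4 | (2S,3S,4E)-N-methoxy-N,2-dimethyl-3-(prop-1-yn-1-yl)hex-4-enamide | CON(C)C(=O)[C@@H](C)[C@@H](C#CC)/C=C/C
F4 | step 9 | (1R,4S,5S,6S)-1,3,6-trimethyl-5-(prop-1-yn-1-yl)cyclohex-2-ene-1,4-diol | CC#C[C@@H]1[C@H](C)[C@@](C)(O)C=C(C)[C@H]1O
F5 | step 9 | 4-O-triethylsilyl ether of F4 | CC#C[C@@H]1[C@H](C)[C@@](C)(O)C=C(C)[C@H]1O[Si](CC)(CC)CC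
F6 | step 9 | all-cis 1,2,3-triol from F5 (ring C3, C4, C5 hydroxyls free, C6 O-triethylsilyl) | CC#C[C@@H]1[C@H](C)[C@@](C)(O)[C@@H](O)[C@@](C)(O)[C@H]1O[Si](CC)(CC)CC
F7 | step 9 | C4 acetate of F6 (6-O-triethylsilyl ether of 16) | CC#C[C@@H]1[C@H](C)[C@@](C)(O)[C@@H](OC(C)=O)[C@@](C)(O)[C@H]1O[Si](CC)(CC)CC
F8 | step 12 | (1R,2S,3S,4S,5S,6R)-2,3,6-trihydroxy-2,5,6-trimethyl-4-[(1E)-2-(triethylsilyl)prop-1-en-1-yl]cyclohexyl acetate | CC[Si](CC)(CC)/C(C)=C/[C@@H]1[C@H](C)[C@@](C)(O)[C@@H](OC(C)=O)[C@@](C)(O)[C@H]1O
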